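In a one-step world X goes to D at a rate proportional to X, and one constant gives the share left at any time, whatever the charge. These flasks can be held against that picture.

| flask | X | Q | remark | time |
|---|---|---|---|---|
| Thursday's | 6.8 × 10⁻⁴ M | 25 µM | run made earlier |  |
| Sunday's | 0.0010 M | 25 µM | run made earlier |  |
| midnight | 5.0 × 10⁻⁴ M | 25 µM |  | 2.5 min |
| dawn | 8.0 × 10⁻⁴ M | 25 µM |  | 2.5 min |

| run | time / s | D / % | X / % |
|---|---|---|---|
| Thursday's | 10.0 | 5.9 | 94.6 |
| Thursday's | 15.0 | 7.9 | 91.5 |
| Thursday's | 25.0 | 13.8 | 86.6 |
| Thursday's | 40.0 | 20.7 | 79.1 |
| Thursday's | 60.0 | 30.0 | 70.0 |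
| Thursday's | 120 | 51.8 | 47.0 |
| Sunday's | 20.0 | 11.5 | 88.4 |
| Sunday's | 40.0 | 21.7 | 78.5 |
| Sunday's | 50.0 | 27.3 | 73.7 |
| Sunday's | 80.0 | 39.0 | 60.8 |
| Sunday's | 120 | 52.7 | 47.3 |

(readings scatter by 0.5 percentage points)

- the average divides the monomer in chains by the number of chains, living and dead together; two radicals that join make one chain
- the numbers in the tables scatter with a standard deviation of 0.5 percentage points
- the earlier runs do not show the number of chains; that part of a forecast is a guess

- which of the two ends with the longer chains by the average number of monomer units in a chain (living and dead chains, two that joined counted as one) ("neither" if they lie within 10%) (midnight / dawn / neither)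
- average number of monomer units in a chain (living and dead chains, two that joined counted as one) at the end, midnight
- average number of monomer units in a chain (living and dead chains, two that joined counted as one) at the end, dawn

Thursday's last reading gives 0.00629 s⁻¹ for the loss constant, the logarithm of charge over X left, divided by time. The field calls this a pseudo-first-order constant.

But a one-step picture needs that constant to ignore the charge. Sunday's run, with 1.47 times Thursday's X, gives 0.00624 s⁻¹, and the two last X readings differ by 0.3 percentage points at a scatter of 0.5 points. Sunday's last row also holds 100% of the X charged as D and X, so X lost can be counted as D.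

A doubt remains: midnight's charge lies below both runs, and the end lies past the last reading. The reckoning takes the constant across both gaps, knowingly:

X left at the end = exp(−loss constant × time) = 38.9%

D at the end: midnight 3.05 × 10⁻⁴ M, dawn 4.89 × 10⁻⁴ M

Length still needs the number of chains, and the runs do not show it. A constant loss constant says that the growing centres hold steady, not how many chains have ended. Yet the two flasks share their Q and their time, and the reckoning gives both the same loss constant. So the reckoning takes their chain numbers as equal, and the number cancels:

dawn length / midnight length = 1.60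

Dawn should therefore be longer, by more than the margin. This reckoning stops at that ratio, while the forecast names dawn and goes on to 12 for midnight and 19.3 for dawn, on “quick initiation with no noticeable termination, one chain per Q”.

The flasks end at 176 units for midnight and 280 for dawn, a factor of 1.59 in favour of dawn. X left stands at 39% in midnight and 40% in dawn.

    Q → 2 L (k = 4.70 × 10⁻⁴ s⁻¹)
    X + L → Z + D (k = 6.90 × 10⁶ L mol⁻¹ s⁻¹)
    X + Z → D + Z, rate k3*[Z]*[X] (k = 1.30 × 10⁵ L mol⁻¹ s⁻¹)
    2 Z → J (k = 5.00 × 10⁶ L mol⁻¹ s⁻¹)

The growth step by itself gives its constant times standing Z: in dawn at 1.25 min, 1.3 × 10⁵ L mol⁻¹ s⁻¹ times 4.76 × 10⁻⁸ M is 0.00619 s⁻¹. A neighbour of dawn holds 4.2 × 10⁻⁵ M of Q, and its Z stands at 6.07 × 10⁻⁸ M against dawn's 4.68 × 10⁻⁸ M, a ratio of 1.30, with 1.30 for the square root of the ratio of the Q charges. Scaled by that root, the loss constant becomes 0.00816 s⁻¹ and leaves 29.4% of X. The neighbour ends with 29.9% of X, and its chains average 194 units, shorter than dawn's 280.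

All runs were computed for substances that don't exist, and the scatter is random.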